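You asked me for a quick number on this charge and offered your hunch, so I started from late times, where the zeta and beta runs slow down with substrate still in the flask.

| flask | substrate | reagent | free catalyst | added ligand | remark | time |
|---|---|---|---|---|---|---|
| alpha | 0.25 M | 0.20 M | 0.68 mM | 2.2 mM | run made earlier |  |
| theta | 0.12 M | 0.20 M | 0.68 mM | 2.2 mM | run made earlier |  |
| zeta | 0.50 M | 0.20 M | 0.68 mM | 2.2 mM | run made earlier |  |
| beta | 0.25 M | 0.20 M | 1 mM | 2.2 mM | run made earlier |  |
| Thursday's | 0.25 M | 0.200 M | 0.68 mM | 2.2 mM | one stirred flow tank at steady state, fed with the mixture as stated, mean residence time 2.0 d |  |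
| Sunday's | 0.25 M (fed, over 1.60 d) | 0.200 M | 0.68 mM | 2.2 mM | all but substrate at the start; substrate goes in evenly over 1.60 d, the run ends at 2.0 d | 2.0 d |
| Saturday's | 0.25 M | 0.200 M | 0.68 mM | 2.2 mM | a closed flask charged with all of it at once and left for 2.0 d | 2.0 d |
| Tuesday's | 0.25 M | 0.200 M (fed, over 1.60 d) | 0.68 mM | 2.2 mM | all but reagent at the start; reagent goes in evenly over 1.60 d, the run ends at 2.0 d | 2.0 d |

alpha run (percent of the substrate charged)

| time / h | target / % | substrate / % |
|---|---|---|
| 4.00 | 13.8 | 85.7 |
| 10.0 | 31.4 | 69.0 |
| 20.0 | 45.8 | 54.7 |
| 30.0 | 52.3 | 47.6 |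

theta run (percent of the substrate charged)

| time / d | target / % | substrate / % |
|---|---|---|
| 0.625 | 65.4 | 34.7 |
| 1.25 | 85.8 | 13.5 |
| 1.67 | 91.4 | 8.7 |
| 2.50 | 96.1 | 3.6 |

zeta run (percent of the substrate charged)

| time / d | target / % | substrate / % |
|---|---|---|
| 0.208 | 9.2 | 90.1 |
| 0.417 | 17.7 | 82.9 |
| 1.04 | 26.8 | 73.9 |
| 2.50 | 29.4 | 71.0 |

beta run (percent of the substrate charged)

| time / d | target / % | substrate / % |
|---|---|---|
| 0.625 | 49.2 | 49.3 |
| 1.25 | 59.8 | 40.0 |
| 1.67 | 62.8 | 37.0 |
| 2.50 | 63.7 | 35.5 |

(scatter of a reading: 0.5 percentage points)

- order of the set-ups by the amount of target at the outlet or at the end, in percent of the substrate put in, highest first (Thursday's / Sunday's / Saturday's / Tuesday's)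
- amount of target at the outlet or at the end, in percent of the substrate put in, Thursday's
- amount of target at the outlet or at the end, in percent of the substrate put in, Sunday's
- amount of target at the outlet or at the end, in percent of the substrate put in, Saturday's
- amount of target at the outlet or at the end, in percent of the substrate put in, Tuesday's

- the stated concentrations are those of everything mixed, before any reaction; amounts are the same in each set-up
- the earlier runs were read with a standard deviation of 0.5 percentage points
- the feed brings no volume worth counting
- the earlier runs were made in a closed, stirred flask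

Between 1.04 d and 2.50 d the zeta run moved from 26.8% to 29.4% of target, with 71.0% of its substrate unreacted. It ended at [target] = 0.147 M. I called the [target] near which a closed flask with 0.68 mM of free catalyst, 0.20 M of reagent and 2.2 mM of added ligand levels off the ceiling, and I took this last reading of the zeta run for it. The theta run ended at 0.115 M, which is lower, with 3.6% of its substrate left, so it did not test the ceiling.

The beta run, with 1 mM of free catalyst, ended at 0.159 M. In powers of ten, the catalyst rose by 0.167 and the ceiling by 0.0348. As a reading, the ceiling therefore went as the power 0.208 of catalyst, though those runs also differ in substrate. So these two readings do not show a fixed turnover number.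

For Saturday's closed flask, with 0.25 M of substrate, I therefore reckoned a ceiling at 58.8% of its charge. The alpha run, on the same charge, already stood at 52.3% after 30.0 h, a shorter time than Saturday's 2.0 d. I put Saturday's between those two figures, and the other set-ups, with the same catalyst, at or below that share.

The forecast gave 61% for Thursday's, 52% for Sunday's, 57% for Saturday's and 65% for Tuesday's, in the order Tuesday's > Thursday's > Saturday's > Sunday's, reasoning that “Dosing reagent should be best, and the tank also helps”. Its Tuesday's figure stood above my share, and so did its Thursday's.

The flasks gave Saturday's > Sunday's > Tuesday's > Thursday's: 56.3%, 53.2%, 45.4% and 36.4% in that order, the highest still under my share.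

    catalyst intermediate A + target → spent catalyst (k = 4.10 × 10⁻⁴ /M/s)
    reagent + catalyst intermediate B ⇌ catalyst intermediate C (K = 14.0 /M, k = 0.270 /M/s)
    catalyst intermediate A ⇌ catalyst intermediate B (K = 0.680, k = 0.0490 /s)
    substrate + free catalyst ⇌ catalyst intermediate A (K = 16.0 /M, k = 14.0 /M/s)
    free catalyst + added ligand ⇌ idle complex, settled at all times (K = 710 /M)
    catalyst intermediate C → free catalyst + target (k = 0.0150 /s)

Left for 20.0 d, Saturday's flask reached 58.2%, against the ceiling's 58.8%. Saturday's had half of its turnover of substrate with free catalyst up to the asked time behind it by 0.367 d, against the 2.0 d it was given, and at 2.0 d 90.2% of the catalyst charged stood as spent catalyst, with 43% of the substrate and 29% of the reagent left. For the neighbouring flask with 0.42 M of substrate, otherwise like Saturday's, the ceiling gives 35.0%; that flask gave 34.2%.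

The earlier runs and the new flask were generated by integration with constants of no real substance; scatter was added.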